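The north-east run, charged with more L than the west run, had turned less of its charge into D by its last reading, and I took that comparison to this flask.

in all of them: G 200 mM (held)
- west: L 1 M; run made earlier
- north-east: L 1.5 M; run made earlier
- flask: L 2.0 M; time 15 min

| run | time / min | D / % |
|---|---|---|
| west | 1.00 | 0.7 |
| west | 3.00 | 2.7 |
| west | 6.00 | 5.3 |
| west | 10.0 | 8.9 |
| north-east | 1.00 | 1.0 |
| north-east | 3.00 | 1.7 |
| north-east | 6.00 | 5.1 |
| north-east | 10.0 | 7.1 |

(readings scatter by 0.5 percentage points)

- the earlier runs were read with a standard deviation of 0.5 percentage points
- at the start none of G is in solution
- J is what G becomes in solution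

- how much D there is at 15 min, in percent of the L charged
- concentration of J in solution at 15 min, in percent of saturation

I reckoned with the rate alone, in fractions of the charge. D at the last reading over its time gave 0.00890 min⁻¹ in the west run and 0.00710 min⁻¹ in the north-east run, which, read with the scatter of those readings, made an apparent order of this fractional rate in the charge of −0.557, and carrying that to the flask's charge slowed the west rate by a factor 0.680 to 0.00605 min⁻¹, which is the mean rate, the fraction of the charge becoming D per minute averaged from the start. Replacing the curve by this mean was the risk, since the last stretch of the north-east run went at a factor 0.704 of its own mean and that of the west run at 1.01, both readings with their scatter. The straight line gave 9.07%, while the north-east factor over the stretch beyond the readings gave 8.18%, an error of 0.89 percentage points, and I committed to the straight figure.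

The forecast, built on “gas transfer in series with a reaction first order in L and J”, gave 8.8% of D (7.4% to 10.4%), below my figure, and J at 38% of saturation (18% to 65%).

The flask held 7.22% of D, within the forecast's tolerance, with J at 54.2% of saturation, 16 points above the forecast.

    J ⇌ Q (K = 21.7, k = 0.120 min⁻¹)
    L → X (k = 0.00207 min⁻¹)
    L + D → E (k = 0.0640 M⁻¹ min⁻¹)
    L + J ⇌ D (K = 3.38 M⁻¹, k = 0.144 M⁻¹ min⁻¹)
    G ⇌ J, rate k5*(csat - [J]) (kL = 0.337 min⁻¹)

The flask's mean rate was 0.00481 min⁻¹, slower than my 0.00605 min⁻¹. Part of the reason D stood this low in the flask was two things acting together, the conversion of L + D into E and the drag of G across to J: the run without the first reached 13.7% of D, the run without the second 13.4%. In the neighbouring flask with 0.50 M of L, the mean rate carried by the same order gave 0.0131 min⁻¹ and so 19.6% of D at 15 min; the computed flask held 14.1%, again lower.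

The numbers in the tables come from a simulation with constants of no real substance; the scatter is artificial.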